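**Retrosynthetic overview**
1. Target ⇒ C3 phosphonoacetate 11 + dienal 16: a last-step Horner–Wadsworth–Emmons reaction completes the trienoate; 13-OH comes from allylic oxidation, 9α-OH/10α-H from hydroboration of a 9-ene.
2. 3α-Hydroxyeremophiladienone 4 ⇒ 3α,4α-epoxyeudesmane 3 by an epoxide-triggered 1,2-hydride/1,2-methyl shift (eudesmane → eremophilane, the aristolochene-type shift).
3. Eudesmadienone 2 ⇒ germacrone 1 by an enantioselective proton-initiated transannular cyclisation.
4. Ring order: the ten-membered ring is bought; rings A and B are formed together in step 1; afterwards only the methyl group migrates.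

Assumption: germacrone is taken as a cheap commercial terpene (bulk isolate of zdravets oil); α/β refer to the usual drawing in which the C5/C10 methyl is β.

**Step 1**
Reactants: 1 germacrone
Product: 2 (5R,10R)-eudesma-3,7(11)-dien-8-one (trans-fused 10β-methyl 5α-H)
Conditions: IDPi Brønsted acid (BINOL-derived imidodiphosphorimidate with 3,3′-aryl groups and N-triflyl groups; enantiomer and aryl group fixed by screening), 5 mol %, toluene, −40 °C
Reagents that add atoms: none
Why: Proposed new method: the enantiomeric crossed conformers of germacrone interconvert quickly, the confined chiral acid (hydrogen-bonded to the C8 ketone) protonates C1 of one of them, the 4,5-olefin closes the C5–C10 bond through a chair–chair transition state (10β-methyl and 5α-H set together, trans-fused) and the chiral anion removes the axial H-3 of the C4 cation to give the 3-ene; the closest known reactions are the achiral-acid transannular cyclisation of germacrone to selinadienones and IDPi-catalysed enantioselective cation–olefin (polyene) cyclisations.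

**Step 2**
Reactants: 2 (5R,10R)-eudesma-3,7(11)-dien-8-one
Product: 3 (3R,4S,5R,10R)-3α,4α-epoxyeudesm-7(11)-en-8-one
Conditions: DMDO (1.1 equiv), acetone, 0 °C
Reagents that add atoms: dimethyldioxirane, CC1(C)OO1
Why: Electrophilic dioxirane epoxidation takes the electron-rich trisubstituted 3-ene and not the enone, and attacks the α face because the axial 10β-methyl shields the β face, which sets C3 and C4.

**Step 3**
Reactants: 3 (3R,4S,5R,10R)-3α,4α-epoxyeudesm-7(11)-en-8-one
Product: 4 (3R,4R,5R)-3-hydroxyeremophila-7(11),9-dien-8-one (3α-OH 4β-Me 5β-Me)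
Conditions: BF3·OEt2 (0.3 equiv), CH2Cl2, −78 to −20 °C
Reagents that add atoms: none
Why: Proposed new method: BF3 opens the epoxide at tertiary C4, the 3α-oxygen stays axial so the equatorial H-3 lies in the nodal plane of the cation and the Meinwald ketone is disfavoured, the axial H-5α shifts to C4 (4α-H, 4β-Me), the axial 10β-methyl then migrates antiperiplanar to C5 (5β-Me) and the C10 cation loses the acidic H-9 to give the conjugated 9-en-8-one, so C4 and C5 are fixed suprafacially by the substrate; the closest known reactions are Westphalen/friedelane-type backbone rearrangements of steroidal epoxides and the acid-mediated methyl shift of 4,5-epoxyeudesmanes to eremophilanes.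

**Step 4**
Reactants: 4 (3R,4R,5R)-3-hydroxyeremophila-7(11),9-dien-8-one; 5 (diethoxyphosphoryl)acetic acid
Product: 6 (3R,4R,5R)-8-oxoeremophila-7(11),9-dien-3-yl (diethoxyphosphoryl)acetate
Conditions: DCC, DMAP (cat.), CH2Cl2, 0 °C to rt
Reagents that add atoms: none
Why: Steglich esterification of the only free hydroxyl with retention at C3 installs a masked side chain that survives the borane, MnO2 and SeO2 steps, which a triene would not.

**Step 5**
Reactants: 6 (3R,4R,5R)-8-oxoeremophila-7(11),9-dien-3-yl (diethoxyphosphoryl)acetate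
Product: 8 (3R,4R,5R,9S,10R)-8,9-dihydroxyeremophil-7(11)-en-3-yl (diethoxyphosphoryl)acetate (both C8 epimers), via organoborane 7 (not isolated)
Conditions: BH3·SMe2 (2.2 equiv), THF, −20 to 0 °C; then 30% H2O2, aq. NaOAc, 0 °C to rt
Reagents that add atoms: hydrogen peroxide, OO (oxygen on C9); borane–dimethyl sulfide, C[S+](C)[BH3-] (boron in 7 only)
Why: Hydroboration–oxidation: BH3 first reduces the C8 ketone (1,2) and then adds syn across the trisubstituted 9-ene with boron on C9 from the α face, away from the axial 5β-methyl (the pattern of 5-ene steroids), so that oxidation with retention gives 9α-OH and 10α-H (trans-decalin) in one event, while the more hindered tetrasubstituted 7(11)-ene reacts more slowly.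

**Step 6**
Reactants: 8 (3R,4R,5R,9S,10R)-8,9-dihydroxyeremophil-7(11)-en-3-yl (diethoxyphosphoryl)acetate
Product: 9 (3R,4R,5R,9S,10R)-9-hydroxy-8-oxoeremophil-7(11)-en-3-yl (diethoxyphosphoryl)acetate
Conditions: MnO2 (activated, excess), CH2Cl2, rt
Reagents that add atoms: none
Why: Chemoselective MnO2 oxidation of the allylic C8 carbinol (both epimers converge) restores the enone and leaves the non-allylic 9α-hydroxyl alone.

**Step 7**
Reactants: 9 (3R,4R,5R,9S,10R)-9-hydroxy-8-oxoeremophil-7(11)-en-3-yl (diethoxyphosphoryl)acetate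
Product: 11 (3R,4R,5R,9S,10R,7(11)E)-9,13-dihydroxy-8-oxoeremophil-7(11)-en-3-yl (diethoxyphosphoryl)acetate, via enal 10 (not isolated)
Conditions: SeO2 (2 equiv), 1,4-dioxane, 70 °C; then NaBH4, EtOH, −40 °C
Reagents that add atoms: selenium dioxide, O=[Se]=O
Why: Riley allylic oxidation (ene reaction then [2,3]-shift) followed by borohydride reduction of the over-oxidised enal: selenium bonds to the enone α-carbon C7 so only the γ-methyls are oxidised, the E product (oxygen on the methyl remote from C8=O) is the isomer that persists because the Z isomer closes onto the ketone to a hemiketal/furan that is separated, and NaBH4 at −40 °C reduces only the aldehyde.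

**Step 8**
Reactants: 12 hexanal; 13 diethyl [(2E)-3-cyano-2-methylprop-2-en-1-yl]phosphonate
Product: 14 (2E,4E)-3-methyldeca-2,4-dienenitrile
Conditions: NaH, THF, 0 °C to rt
Reagents that add atoms: none
Why: Vinylogous Horner–Wadsworth–Emmons olefination gives the new 4E alkene, and the 2E geometry comes from the reagent (about 3:1, the minor 2Z isomer is removed by chromatography).

**Step 9**
Reactants: 14 (2E,4E)-3-methyldeca-2,4-dienenitrile
Product: 16 (2E,4E)-3-methyldeca-2,4-dienal, via aluminoimine 15 (not isolated)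
Conditions: iBu2AlH (1.1 equiv), toluene, −78 °C; then 1 M HCl, 0 °C
Reagents that add atoms: water, O (aldehyde oxygen); diisobutylaluminium hydride, CC(C)C[AlH]CC(C)C (aluminium in 15 only)
Why: Partial hydride reduction of the nitrile stops at the N-aluminoimine, which is hydrolysed to the aldehyde without change of the diene geometry.

**Step 10**
Reactants: 11 (3R,4R,5R,9S,10R,7(11)E)-9,13-dihydroxy-8-oxoeremophil-7(11)-en-3-yl (diethoxyphosphoryl)acetate; 16 (2E,4E)-3-methyldeca-2,4-dienal
Product: 17 (3R,4R,5R,9S,10R,7(11)E)-9,13-dihydroxy-8-oxoeremophil-7(11)-en-3-yl (2E,4E,6E)-5-methyldodeca-2,4,6-trienoate (CNP0226738.2)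
Conditions: LiOH·H2O, 4 Å molecular sieves, THF, rt
Reagents that add atoms: none
Why: Horner–Wadsworth–Emmons olefination of the stabilised phosphonoacetate with the enal gives the 2E alkene of the trienoate under conditions mild enough for the free hydroxyls, the α-ketol and the enone.

**Compound list**
1 | germacrone, (3E,7E)-3,7-dimethyl-10-(propan-2-ylidene)cyclodeca-3,7-dien-1-one | C/C1=C\CC/C(C)=C/CC(=C(C)C)C(=O)C1 | starting material
2 | (5R,10R)-eudesma-3,7(11)-dien-8-one (10β-Me, 5α-H) | CC1=CCC[C@]2(C)CC(=O)C(=C(C)C)C[C@@H]12 | intermediate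
3 | (3R,4S,5R,10R)-3α,4α-epoxyeudesm-7(11)-en-8-one | C[C@@]12O[C@@H]1CC[C@]3(C)CC(=O)C(=C(C)C)C[C@@H]23 | intermediate
4 | (3R,4R,5R)-3-hydroxyeremophila-7(11),9-dien-8-one (3α-OH, 4β-Me, 5β-Me) | O[C@@H]1CCC2=CC(=O)C(=C(C)C)C[C@]2(C)[C@H]1C | intermediate
5 | (diethoxyphosphoryl)acetic acid | CCOP(=O)(CC(=O)O)OCC | starting material
6 | (3R,4R,5R)-8-oxoeremophila-7(11),9-dien-3-yl (diethoxyphosphoryl)acetate | CCOP(=O)(OCC)CC(=O)O[C@@H]1CCC2=CC(=O)C(=C(C)C)C[C@]2(C)[C@H]1C | intermediate
7 | 9α-boryl-8-boryloxy-10α-H organoborane of 6 (C8 epimers) | CCOP(=O)(OCC)CC(=O)O[C@@H]1CC[C@H]2[C@H](B)C(OB)C(=C(C)C)C[C@]2(C)[C@H]1C | intermediate (not isolated)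
8 | (3R,4R,5R,9S,10R)-8,9-dihydroxyeremophil-7(11)-en-3-yl (diethoxyphosphoryl)acetate (9α-OH, 10α-H; C8 epimers) | CCOP(=O)(OCC)CC(=O)O[C@@H]1CC[C@H]2[C@H](O)C(O)C(=C(C)C)C[C@]2(C)[C@H]1C | intermediate
9 | (3R,4R,5R,9S,10R)-9-hydroxy-8-oxoeremophil-7(11)-en-3-yl (diethoxyphosphoryl)acetate | CCOP(=O)(OCC)CC(=O)O[C@@H]1CC[C@H]2[C@H](O)C(=O)C(=C(C)C)C[C@]2(C)[C@H]1C | intermediate
10 | (3R,4R,5R,9S,10R,7(11)E)-9-hydroxy-8,13-dioxoeremophil-7(11)-en-3-yl (diethoxyphosphoryl)acetate (enal) | CCOP(=O)(OCC)CC(=O)O[C@@H]1CC[C@H]2[C@H](O)C(=O)/C(=C(\C)C=O)C[C@]2(C)[C@H]1C | intermediate (not isolated)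
11 | (3R,4R,5R,9S,10R,7(11)E)-9,13-dihydroxy-8-oxoeremophil-7(11)-en-3-yl (diethoxyphosphoryl)acetate | CCOP(=O)(OCC)CC(=O)O[C@@H]1CC[C@H]2[C@H](O)C(=O)/C(=C(\C)CO)C[C@]2(C)[C@H]1C | intermediate
12 | hexanal | CCCCCC=O | starting material
13 | diethyl [(2E)-3-cyano-2-methylprop-2-en-1-yl]phosphonate | CCOP(=O)(OCC)C/C(C)=C/C#N | starting material
14 | (2E,4E)-3-methyldeca-2,4-dienenitrile | CCCCC/C=C/C(C)=C/C#N | intermediate
15 | N-(diisobutylalumino)imine of 16 | CCCCC/C=C/C(C)=C/C=N[Al](CC(C)C)CC(C)C | intermediate (not isolated)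
16 | (2E,4E)-3-methyldeca-2,4-dienal | CCCCC/C=C/C(C)=C/C=O | intermediate
17 | (3R,4R,5R,9S,10R,7(11)E)-9,13-dihydroxy-8-oxoeremophil-7(11)-en-3-yl (2E,4E,6E)-5-methyldodeca-2,4,6-trienoate | CCCCC/C=C/C(C)=C/C=C/C(=O)O[C@@H]1CC[C@H]2[C@H](O)C(=O)/C(=C(\C)CO)C[C@]2(C)[C@H]1C | target

**Totals**
Total step count: 10. Longest linear sequence: 8 steps (steps 1–7 and 10, from germacrone).

**Three steps most likely to fail**

Step 1 (enantioselectivity and position of the new double bond are unproven). The fallback sets out from 1 and comes back at 2. Germacrone is epoxidised with Shi's D-fructose-derived ketone catalyst and KHSO5 (buffered MeCN/dimethoxymethane, 0 °C) to (1R,10R)-1,10-epoxygermacra-4,7(11)-dien-8-one F1, which is separated from the 4,5-epoxide. InBr3 (10 mol %) in CH2Cl2 then drives the epoxide-initiated transannular cyclisation, whose absolute configuration is fixed by the epoxide, to (1R,5S,10R)-1-hydroxyeudesma-3,7(11)-dien-8-one F2. The 1β-hydroxyl is removed by Barton–McCombie deoxygenation: 1,1′-thiocarbonyldiimidazole/DMAP gives O-[(1R,5S,10R)-8-oxoeudesma-3,7(11)-dien-1-yl] 1H-imidazole-1-carbothioate F3, and Bu3SnH/AIBN in toluene at 100 °C gives 2.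

Step 3 (elimination to allylic alcohols or loss of H-6 may outrun the hydride/methyl shifts, since the leaving oxygen is syn to the migrating H-5α). The fallback sets out from 2 and comes back at 6. NBS in aqueous acetone gives the trans-diaxial bromohydrin (3R,4R,5R,10R)-3-bromo-4-hydroxyeudesm-7(11)-en-8-one F4, and K2CO3 in MeOH closes it to (3S,4R,5R,10R)-3β,4β-epoxyeudesm-7(11)-en-8-one F5. In F5 the C4–O bond is antiperiplanar to H-5α, so BF3·OEt2 now triggers a fully antiperiplanar shift sequence to (3S,4R,5R)-3-hydroxyeremophila-7(11),9-dien-8-one F6. Mitsunobu esterification (PPh3, DIAD, toluene) with acid 5 inverts C3 and gives 6.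

Step 7 (the E/Z ratio of the [2,3]-shift at a tetrasubstituted enone is not predictable, and the α-ketol may be over-oxidised). The fallback sets out from 9 and comes back at 11. It replaces kinetic control by thermodynamic control of the alkene geometry. The SeO2 oxidation is run buffered with pyridine so that the Z hemiketal does not dehydrate, and MnO2 is then added so that all γ-oxidised material reaches the aldehyde level. This gives enal 10 together with (3R,4R,5R,9S,10R,7(11)Z)-9-hydroxy-8,12-dioxoeremophil-7(11)-en-3-yl (diethoxyphosphoryl)acetate F7. The two are a 2-ene-1,4-dicarbonyl pair that equilibrates by reversible conjugate addition (catalytic PhSH/Et3N) toward the E isomer 10, which NaBH4 at −40 °C reduces to 11.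

**Further compounds**
F1 | step 1 | (1R,10R)-1,10-epoxygermacra-4,7(11)-dien-8-one | C[C@]12O[C@@H]1CC/C(C)=C/CC(=C(C)C)C(=O)C2
F2 | step 1 | (1R,5S,10R)-1-hydroxyeudesma-3,7(11)-dien-8-one (1β-OH) | CC1=CC[C@@H](O)[C@]2(C)CC(=O)C(=C(C)C)C[C@@H]12
F3 | step 1 | O-[(1R,5S,10R)-8-oxoeudesma-3,7(11)-dien-1-yl] 1H-imidazole-1-carbothioate | CC1=CC[C@@H](OC(=S)n3ccnc3)[C@]2(C)CC(=O)C(=C(C)C)C[C@@H]12
F4 | step 3 | (3R,4R,5R,10R)-3-bromo-4-hydroxyeudesm-7(11)-en-8-one (3α-Br, 4β-OH) | C[C@]1(O)[C@H](Br)CC[C@]2(C)CC(=O)C(=C(C)C)C[C@@H]12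
F5 | step 3 | (3S,4R,5R,10R)-3β,4β-epoxyeudesm-7(11)-en-8-one | C[C@]12O[C@H]1CC[C@]3(C)CC(=O)C(=C(C)C)C[C@@H]23
F6 | step 3 | (3S,4R,5R)-3-hydroxyeremophila-7(11),9-dien-8-one (3β-OH) | O[C@H]1CCC2=CC(=O)C(=C(C)C)C[C@]2(C)[C@H]1C
F7 | step 7 | (3R,4R,5R,9S,10R,7(11)Z)-9-hydroxy-8,12-dioxoeremophil-7(11)-en-3-yl (diethoxyphosphoryl)acetate | CCOP(=O)(OCC)CC(=O)O[C@@H]1CC[C@H]2[C@H](O)C(=O)/C(=C(/C)C=O)C[C@]2(C)[C@H]1C
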